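**Retrosynthetic overview**
- Feature: on the catechol ring the free OH sits ortho to the ether oxygen from the para-phenylene ring and para to the CH2CH2 bridge. This is the pattern left by ortho C–O coupling of two 4-alkylphenols.
- Key disconnection: this catechol-ring C–O(aryl) bond. It opens to a seco bis-phenol with a 3,5-dibromo-4-hydroxyphenyl end (to be oxidised) and a 3,5-dichloro-4-hydroxyphenyl end (oxygen nucleophile). Tl(III) oxidation followed by zinc reduction closes the 18-membered ring, the only ring formed; the four six-membered rings are bought.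
- Seco chain: the quinone-ring–O–meta-phenylene ether comes from SNAr on 2-fluoro-3,6-dimethoxybenzaldehyde. Two Wittig olefinations build the bridges (central CHO with the dichlorobenzyl ylide, then the meta-phenylene ylide with the dibromobenzaldehyde), and one double diimide reduction saturates them.
- The quinone travels as its dimethyl ether and is switched to the Tl(III)-inert diacetate before the key step. Afterwards come hydrodehalogenation, acetate methanolysis and Ag2O oxidation.

Key step: step 14

Assumption: the target has no stereocentre and the 18-membered ring is taken as conformationally mobile (no stable planar chirality), so no enantioselective step is needed.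

Step 1
Reactants: 1 2-fluoro-1,4-dimethoxybenzene
Product: 3 2-fluoro-3,6-dimethoxybenzaldehyde, via (2-fluoro-3,6-dimethoxyphenyl)lithium 2 (not isolated)
Conditions: n-BuLi, THF, −78 °C; DMF, −78 °C → rt; aq. HCl
Reagents that add atoms: N,N-dimethylformamide, CN(C)C=O
Why: Directed ortho-metalation removes the most acidic C–H (flanked by F and OMe), the o-fluoroaryllithium does not lose LiF at −78 °C, and DMF formylates it.

Step 2
Reactants: 3 2-fluoro-3,6-dimethoxybenzaldehyde, 4 3-hydroxybenzyl alcohol
Product: 5 2-[3-(hydroxymethyl)phenoxy]-3,6-dimethoxybenzaldehyde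
Conditions: K2CO3, DMF, 110 °C
Reagents that add atoms: none
Why: In this nucleophilic aromatic substitution (addition–elimination) the phenoxide of 4 displaces the fluoride ortho to the formyl group, and carbonate deprotonates only the phenol, so the two future bridge carbons stay differentiated as CHO and CH2OH.

Step 3
Reactants: 6 3,5-dichloro-4-hydroxybenzaldehyde
Product: 7 4-(benzyloxy)-3,5-dichlorobenzaldehyde
Conditions: BnBr, K2CO3, DMF, rt → 50 °C
Reagents that add atoms: benzyl bromide, BrCc1ccccc1
Why: Williamson etherification of the acidic 2,6-dichlorophenol installs a benzyl ether that tolerates the base, mild acid, diimide and Ce(IV) steps ahead and can later be cleaved without hydrogen.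

Step 4
Reactants: 7 4-(benzyloxy)-3,5-dichlorobenzaldehyde
Product: 8 [4-(benzyloxy)-3,5-dichlorophenyl]methanol
Conditions: NaBH4, MeOH–THF, 0 °C
Reagents that add atoms: none
Why: Borohydride reduction of the aldehyde leaves the aryl chlorides and the benzyl ether untouched.

Step 5
Reactants: 8 [4-(benzyloxy)-3,5-dichlorophenyl]methanol
Product: 9 [4-(benzyloxy)-3,5-dichlorobenzyl]triphenylphosphonium bromide
Conditions: PPh3·HBr, MeCN, reflux
Reagents that add atoms: triphenylphosphine hydrobromide, [Br-].c1ccc(cc1)[PH+](c1ccccc1)c1ccccc1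
Why: Phosphonium salt formation by acid-activated substitution of the benzylic alcohol works because the alcohol oxygen is far more basic than the dihaloaryl ether oxygen, so only the CH2OH carbon is substituted.

Step 6
Reactants: 9 [4-(benzyloxy)-3,5-dichlorobenzyl]triphenylphosphonium bromide, 5 2-[3-(hydroxymethyl)phenoxy]-3,6-dimethoxybenzaldehyde
Product: 11 [3-(2-{2-[4-(benzyloxy)-3,5-dichlorophenyl]ethenyl}-3,6-dimethoxyphenoxy)phenyl]methanol (E/Z mixture), via [4-(benzyloxy)-3,5-dichlorobenzylidene]triphenylphosphorane 10 (not isolated)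
Conditions: t-BuOK, THF, 0 °C; then 5, 0 °C → rt
Reagents that add atoms: none
Why: In this Wittig olefination with a semi-stabilised benzylide the free alcohol of 5 is much less acidic than the phosphonium salt and does not quench the ylide, and the alkene geometry is irrelevant because step 10 saturates it.

Step 7
Reactants: 11 [3-(2-{2-[4-(benzyloxy)-3,5-dichlorophenyl]ethenyl}-3,6-dimethoxyphenoxy)phenyl]methanol
Product: 12 [3-(2-{2-[4-(benzyloxy)-3,5-dichlorophenyl]ethenyl}-3,6-dimethoxyphenoxy)benzyl]triphenylphosphonium bromide (E/Z mixture)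
Conditions: PPh3·HBr, MeCN, reflux
Reagents that add atoms: triphenylphosphine hydrobromide, [Br-].c1ccc(cc1)[PH+](c1ccccc1)c1ccccc1
Why: Phosphonium salt formation from the benzylic alcohol uses a reagent too weakly acidic to protonate the stilbene or cleave the aryl ethers.

Step 8
Reactants: 13 3,5-dibromo-4-hydroxybenzaldehyde
Product: 14 4-(benzyloxy)-3,5-dibromobenzaldehyde
Conditions: BnBr, K2CO3, DMF, rt → 50 °C
Reagents that add atoms: benzyl bromide, BrCc1ccccc1
Why: Williamson etherification masks the acidic phenol, whose phenoxide would otherwise deactivate the aldehyde towards the ylide.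

Step 9
Reactants: 12 [3-(2-{2-[4-(benzyloxy)-3,5-dichlorophenyl]ethenyl}-3,6-dimethoxyphenoxy)benzyl]triphenylphosphonium bromide, 14 4-(benzyloxy)-3,5-dibromobenzaldehyde
Product: 16 bis-stilbene 2-{3-[2-(4-benzyloxy-3,5-dibromophenyl)ethenyl]phenoxy}-3-[2-(4-benzyloxy-3,5-dichlorophenyl)ethenyl]-1,4-dimethoxybenzene (E/Z mixtures), via stilbene benzylidenetriphenylphosphorane 15 (not isolated)
Conditions: t-BuOK, THF, 0 °C; then 14, 0 °C → rt
Reagents that add atoms: none
Why: Wittig olefination of an unhindered, electron-poor aldehyde with the benzylide formed by deprotonating 12 is fast, and the aryl bromides are inert to alkoxide at this temperature.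

Step 10
Reactants: 16 bis-stilbene
Product: 17 2-{3-[2-(4-benzyloxy-3,5-dibromophenyl)ethyl]phenoxy}-3-[2-(4-benzyloxy-3,5-dichlorophenyl)ethyl]-1,4-dimethoxybenzene
Conditions: TsNHNH2 (excess, in portions), NaOAc, THF–H2O, reflux
Reagents that add atoms: none
Why: Diimide reduction delivers H2 in a concerted way to both C=C bonds only, sparing the C–Br, C–Cl and O–benzyl bonds that catalytic hydrogenation would cleave.

Step 11
Reactants: 17 bis-bibenzyl dimethyl ether
Product: 18 2-{3-[2-(4-benzyloxy-3,5-dibromophenyl)ethyl]phenoxy}-3-[2-(4-benzyloxy-3,5-dichlorophenyl)ethyl]-1,4-benzoquinone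
Conditions: (NH4)2Ce(NO3)6, MeCN–H2O (a little CH2Cl2 for solubility), 0 °C
Reagents that add atoms: water, O
Why: In this oxidative demethylation with cerium(IV) only the trioxygenated ring is electron-rich enough to be oxidised, water adds at the two OMe-bearing carbons and methanol leaves.

Step 12
Reactants: 18 bis-benzyl ether quinone
Product: 20 2-{3-[2-(4-benzyloxy-3,5-dibromophenyl)ethyl]phenoxy}-3-[2-(4-benzyloxy-3,5-dichlorophenyl)ethyl]benzene-1,4-diyl diacetate, via bis-benzyl ether hydroquinone 19 (not isolated)
Conditions: Na2S2O4, THF–H2O, rt; phase cut; then Ac2O, pyridine, DMAP (cat.), CH2Cl2, 0 °C → rt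
Reagents that add atoms: acetic anhydride, CC(=O)OC(C)=O
Why: Dithionite reduction of the quinone and immediate O-acetylation of the air-sensitive hydroquinone turn this ring into an electron-poor diacetate that the later oxidant cannot attack.

Step 13
Reactants: 20 bis-benzyl ether diacetate
Product: 21 seco bis-phenol 2-{3-[2-(3,5-dibromo-4-hydroxyphenyl)ethyl]phenoxy}-3-[2-(3,5-dichloro-4-hydroxyphenyl)ethyl]benzene-1,4-diyl diacetate
Conditions: BCl3, pentamethylbenzene, CH2Cl2, −78 → −40 °C; aq. work-up
Reagents that add atoms: none
Why: Lewis-acid debenzylation of aryl benzyl ethers with a non-basic cation scavenger releases both good leaving-group dihalophenols at low temperature, where aryl acetates, aryl halides and diaryl ethers persist.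

Step 14
Reactants: 21 seco bis-phenol
Product: 23 halogenated macrocyclic diaryl ether (18-membered ring; hydroquinone diacetate; two Cl flanking the new ether oxygen on the para-phenylene ring; one Br ortho to the free OH on the catechol ring), via macrocyclic 6-aryloxy-2,6-dibromocyclohexa-2,4-dienone 22 (not isolated)
Conditions: Tl(NO3)3·3H2O, MeOH–THF, high dilution (ca. 1 mM), −20 → 0 °C; then Zn dust, AcOH, rt
Reagents that add atoms: none
Why: Ligand exchange binds Tl(III) to the oxygen of the more easily oxidised 2,6-dibromophenol and two-electron loss of Tl(I) leaves a phenoxonium equivalent, to whose bromine-bearing ortho carbon the 2,6-dichlorophenol oxygen adds to give dienone 22; zinc in acetic acid then reduces the C(sp3)–Br bond next to the carbonyl, bromide leaves and the ring rearomatises to the 2-aryloxy-6-bromophenol of 23. The closest known reaction type is the thallium(III) nitrate oxidative macrocyclisation of ortho,ortho'-dihalogenated bis-phenols to cyclic diaryl ethers, finished by zinc reduction. The 18-membered ring is closed end to end by intramolecular attack of the phenol oxygen on the oxidised ring (macro-etherification at the catechol-ring C–O bond), and high dilution holds back intermolecular coupling. The only new sp3 centre, C(Br)(OAr) of 22, forms as a racemate and is erased on rearomatisation, so no stereocentre has to be controlled. The step needs the right assignment of roles and C–O over C–C coupling: the lower oxidation potential of the dibromophenol makes it the electrophile, the chlorines and the para chain block every carbon site of the nucleophilic ring so that only its oxygen can bond, and the two ortho carbons of the dibromo ring are equivalent, so one constitution results. The diacetate ring is too electron-poor to be oxidised, 22 has no free phenol left for over-oxidation, and para capture by methanol gives a quinol ether that zinc returns to 21.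

Step 15
Reactants: 23 halogenated macrocyclic diaryl ether
Product: 24 halogen-free macrocyclic hydroquinone diacetate (free catechol-ring OH)
Conditions: H2 (3 atm), 10% Pd/C, NaOAc, EtOAc–EtOH, rt
Reagents that add atoms: none
Why: Catalytic hydrodehalogenation removes the bromine and both chlorines with acetate as acid scavenger, and the molecule holds no benzylic C–O bond or alkene that hydrogen could attack.

Step 16
Reactants: 24 macrocyclic hydroquinone diacetate
Product: 25 macrocyclic hydroquinone (three free OH groups)
Conditions: HCl (cat.), degassed MeOH–THF, Ar, rt → 40 °C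
Reagents that add atoms: none
Why: Acid-catalysed transesterification (methanolysis) of the aryl acetates avoids phenoxide formation, so the hydroquinone is not oxidised by air and the aryloxy group is not exposed to methoxide.

Step 17
Reactants: 25 macrocyclic hydroquinone
Product: 26 marchantinquinone
Conditions: Ag2O (slight excess), MgSO4, Et2O–CH2Cl2, rt, dark
Reagents that add atoms: none
Why: Silver(I) oxide oxidation takes the hydroquinone to the para-quinone much faster than it touches the isolated 2-aryloxyphenol, so a near-stoichiometric charge should give the target.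

**Compound list**
1 | 2-fluoro-1,4-dimethoxybenzene | COc1ccc(OC)c(F)c1 | starting material
2 | (2-fluoro-3,6-dimethoxyphenyl)lithium | COc1ccc(OC)c([Li])c1F | intermediate
3 | 2-fluoro-3,6-dimethoxybenzaldehyde | COc1ccc(OC)c(C=O)c1F | intermediate
4 | 3-hydroxybenzyl alcohol | OCc1cccc(O)c1 | starting material
5 | 2-[3-(hydroxymethyl)phenoxy]-3,6-dimethoxybenzaldehyde | COc1ccc(OC)c(C=O)c1Oc1cccc(CO)c1 | intermediate
6 | 3,5-dichloro-4-hydroxybenzaldehyde | O=Cc1cc(Cl)c(O)c(Cl)c1 | starting material
7 | 4-(benzyloxy)-3,5-dichlorobenzaldehyde | O=Cc1cc(Cl)c(OCc2ccccc2)c(Cl)c1 | intermediate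
8 | [4-(benzyloxy)-3,5-dichlorophenyl]methanol | OCc1cc(Cl)c(OCc2ccccc2)c(Cl)c1 | intermediate
9 | [4-(benzyloxy)-3,5-dichlorobenzyl]triphenylphosphonium bromide | [Br-].Clc1cc(C[P+](c2ccccc2)(c2ccccc2)c2ccccc2)cc(Cl)c1OCc1ccccc1 | intermediate
10 | [4-(benzyloxy)-3,5-dichlorobenzylidene]triphenylphosphorane | Clc1cc(C=P(c2ccccc2)(c2ccccc2)c2ccccc2)cc(Cl)c1OCc1ccccc1 | intermediate
11 | stilbene alcohol (E/Z mixture) | COc1ccc(OC)c(C=Cc2cc(Cl)c(OCc3ccccc3)c(Cl)c2)c1Oc1cccc(CO)c1 | intermediate
12 | stilbene phosphonium bromide (E/Z mixture) | [Br-].COc1ccc(OC)c(C=Cc2cc(Cl)c(OCc3ccccc3)c(Cl)c2)c1Oc1cccc(C[P+](c2ccccc2)(c2ccccc2)c2ccccc2)c1 | intermediate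
13 | 3,5-dibromo-4-hydroxybenzaldehyde | O=Cc1cc(Br)c(O)c(Br)c1 | starting material
14 | 4-(benzyloxy)-3,5-dibromobenzaldehyde | O=Cc1cc(Br)c(OCc2ccccc2)c(Br)c1 | intermediate
15 | stilbene benzylidenetriphenylphosphorane (ylide formed from 12; E/Z mixture) | COc1ccc(OC)c(C=Cc2cc(Cl)c(OCc3ccccc3)c(Cl)c2)c1Oc1cccc(C=P(c2ccccc2)(c2ccccc2)c2ccccc2)c1 | intermediate
16 | bis-stilbene (E/Z mixtures) | COc1ccc(OC)c(C=Cc2cc(Cl)c(OCc3ccccc3)c(Cl)c2)c1Oc1cccc(C=Cc2cc(Br)c(OCc3ccccc3)c(Br)c2)c1 | intermediate
17 | bis-bibenzyl, dimethyl ether, bis-benzyl ether | COc1ccc(OC)c(CCc2cc(Cl)c(OCc3ccccc3)c(Cl)c2)c1Oc1cccc(CCc2cc(Br)c(OCc3ccccc3)c(Br)c2)c1 | intermediate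
18 | bis-benzyl ether quinone | O=C1C=CC(=O)C(CCc2cc(Cl)c(OCc3ccccc3)c(Cl)c2)=C1Oc1cccc(CCc2cc(Br)c(OCc3ccccc3)c(Br)c2)c1 | intermediate
19 | bis-benzyl ether hydroquinone | Oc1ccc(O)c(CCc2cc(Cl)c(OCc3ccccc3)c(Cl)c2)c1Oc1cccc(CCc2cc(Br)c(OCc3ccccc3)c(Br)c2)c1 | intermediate
20 | bis-benzyl ether hydroquinone diacetate | CC(=O)Oc1ccc(OC(C)=O)c(CCc2cc(Cl)c(OCc3ccccc3)c(Cl)c2)c1Oc1cccc(CCc2cc(Br)c(OCc3ccccc3)c(Br)c2)c1 | intermediate
21 | seco bis-phenol, hydroquinone diacetate | CC(=O)Oc1ccc(OC(C)=O)c(Oc2cccc(CCc3cc(Br)c(O)c(Br)c3)c2)c1CCc1cc(Cl)c(O)c(Cl)c1 | intermediate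
22 | macrocyclic 6-aryloxy-2,6-dibromocyclohexa-2,4-dienone (racemic at the C(Br)(OAr) carbon) | CC(=O)Oc1ccc(OC(C)=O)c2c1CCc1cc(Cl)c(c(Cl)c1)OC1(Br)C=C(C=C(Br)C1=O)CCc1cccc(c1)O2 | intermediate
23 | halogenated macrocyclic diaryl ether, hydroquinone diacetate | CC(=O)Oc1ccc(OC(C)=O)c2c1CCc1cc(Cl)c(c(Cl)c1)Oc1cc(cc(Br)c1O)CCc1cccc(c1)O2 | intermediate
24 | halogen-free macrocycle, hydroquinone diacetate | CC(=O)Oc1ccc(OC(C)=O)c2c1CCc1ccc(cc1)Oc1cc(ccc1O)CCc1cccc(c1)O2 | intermediate
25 | macrocyclic hydroquinone | Oc1ccc(O)c2c1CCc1ccc(cc1)Oc1cc(ccc1O)CCc1cccc(c1)O2 | intermediate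
26 | marchantinquinone | O=C1C=CC(=O)C2=C1CCc1ccc(cc1)Oc1cc(ccc1O)CCc1cccc(c1)O2 | target

Total step count: 17.
Longest linear sequence: 14 steps (6 → 7 → 8 → 9 → 11 → 12 → 16 → 17 → 18 → 20 → 21 → 23 → 24 → 25 → 26).

**Steps most likely to fail**

1. Step 14. Intermolecular coupling may outrun closure of the 18-membered ring. Methanol may capture the oxidised ring before the tethered phenol arrives, and the nitric acid released may start solvolysis of the acetates. The fallback sets out from 21 and comes back at 23, and it moves the oxidation from the metal salt to an electrode. Compound 21 is fed slowly into an undivided cell (glassy-carbon anode, LiClO4 in MeOH–THF). The anode potential is held between the oxidation waves of the dibromophenol and the dichlorophenol, so the role of each phenol is set by the potential and not by ligand exchange on thallium. The protons formed at the anode are consumed at the cathode, so no acid builds up. The crude dienone 22 is then reduced with Zn/AcOH to 23. This fallback makes no compound outside the list (F0).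

2. Step 2. The two methoxy donors slow the addition of phenoxide to the fluoroarene. Forcing the temperature invites degradation of the aldehyde and displacement of the methoxy group ortho to it. The fallback sets out from 4 and comes back at 5, and it replaces the uncatalysed substitution by a copper-catalysed Ullmann etherification. Commercial 2-bromo-1,4-dimethoxybenzene is deprotonated with LDA (THF, −78 °C) at the C–H between Br and OMe and quenched with DMF to give 2-bromo-3,6-dimethoxybenzaldehyde F1. CuI, N,N-dimethylglycine and Cs2CO3 in dioxane at 90 °C then couple it with the phenol of 4 to give 5.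

3. Step 13. The hindered, weakly basic ether oxygens may bind BCl3 slowly. Warming to force the cleavage risks loss or migration of acetyl groups and transfer of benzyl to ring carbon. The fallback sets out from 17 and comes back at 21, bypassing steps 11–13, and it replaces orthogonal protection by differentiation through leaving-group ability. BBr3 (CH2Cl2, −78 °C → rt) cleaves all four alkyl ethers to give the tetraphenol 2-{3-[2-(3,5-dibromo-4-hydroxyphenyl)ethyl]phenoxy}-3-[2-(3,5-dichloro-4-hydroxyphenyl)ethyl]benzene-1,4-diol F2. Immediate treatment with Ac2O/pyridine gives the corresponding tetraacetate F3. Imidazole in MeOH–THF at rt then removes only the two acetates of the dihalophenols (phenol pKa about 7, against about 10 for the hydroquinone esters) and delivers 21.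

Further compounds
F0 | step 14 | none | none
F1 | step 2 | 2-bromo-3,6-dimethoxybenzaldehyde | COc1ccc(OC)c(C=O)c1Br
F2 | step 13 | 2-{3-[2-(3,5-dibromo-4-hydroxyphenyl)ethyl]phenoxy}-3-[2-(3,5-dichloro-4-hydroxyphenyl)ethyl]benzene-1,4-diol | Oc1ccc(O)c(CCc2cc(Cl)c(O)c(Cl)c2)c1Oc1cccc(CCc2cc(Br)c(O)c(Br)c2)c1
F3 | step 13 | tetraacetate of F2 | CC(=O)Oc1ccc(OC(C)=O)c(CCc2cc(Cl)c(OC(C)=O)c(Cl)c2)c1Oc1cccc(CCc2cc(Br)c(OC(C)=O)c(Br)c2)c1
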